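**Retrosynthetic overview**

1. Target ⇒ break O1–C2: acid-mediated SN1 (quinone-methide-type) closure of a 1-aryl-2-methyl-3-benzylbutane-1,4-diol, which places the aryl group trans to the C3 methyl; the MOM groups leave in the same acid.
2. Diol ⇒ guaiacyl-lithium plus a trans-α-methyl-β-(syringylmethyl)-γ-butyrolactone; the methyl comes from enolate alkylation anti to the benzyl group.
3. β-(Arylmethyl)lactone ⇒ copper-catalysed homoconjugate opening of a cyclopropane-fused malonate lactone by the syringyl Grignard (the cyclopropane CH2 is the latent benzylic CH2), then dealkoxycarbonylation.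
4. Cyclopropane-fused lactone ⇒ (R)-epichlorohydrin plus dimethyl malonate: cyclopropane and γ-lactone form together in one operation and fix the C4 stereocentre from the chiral pool.
5. Ring order: cyclopropane and γ-lactone together (step 1) → cyclopropane opened (step 3) → lactone opened (step 7) → tetrahydrofuran closed (step 8).

Assumption: numbers follow the forward route; a metal salt that is only the unprotonated form of an isolated product before work-up is not numbered separately.

**Route**

Step 1
Reactants: 1 dimethyl malonate; 2 (R)-epichlorohydrin [(2R)-2-(chloromethyl)oxirane]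
Product: 6 methyl (1S,5R)-2-oxo-3-oxabicyclo[3.1.0]hexane-1-carboxylate, via chlorohydrin 3 (not isolated), via epoxide 4 (not isolated), via cyclopropylmethanol 5 (not isolated)
Conditions: NaOMe (1.0 equiv), MeOH, rt → reflux
Reagents that add atoms: none
Why: Tandem malonate alkylation / 3-exo-tet cyclopropanation / lactonisation: the malonate anion opens the epoxide of 2 at CH2 to give 3, the alkoxide closes to epoxide 4, the malonate anion of 4 attacks the stereogenic CH with inversion to give 5, and the cis CH2OH lactonises onto an ester, so cyclopropane and γ-lactone arise in one operation with C5 (later C4 of the target) taken from the chiral pool and C1 fixed by the obligatory cis fusion; the risk is a minor direct displacement of chloride, which leads to the enantiomer and erodes the ee.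

Step 2
Reactants: 7 4-bromo-2,6-dimethoxyphenol
Product: 8 5-bromo-1,3-dimethoxy-2-(methoxymethoxy)benzene
Conditions: MOMCl, i-Pr2NEt, CH2Cl2, 0 °C → rt
Reagents that add atoms: chloromethyl methyl ether, COCCl
Why: O-Alkylation of the phenol (Williamson-type acetal formation) masks the acidic OH so that the bromide can be converted into a Grignard reagent; no stereocentre is involved.

Step 3
Reactants: 8 5-bromo-1,3-dimethoxy-2-(methoxymethoxy)benzene; 6 methyl (1S,5R)-2-oxo-3-oxabicyclo[3.1.0]hexane-1-carboxylate
Product: 10 methyl (3S,4R)-4-{[3,5-dimethoxy-4-(methoxymethoxy)phenyl]methyl}-2-oxooxolane-3-carboxylate, via Grignard reagent 9 (not isolated)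
Conditions: Mg, THF, 50 °C; then CuI (10 mol %), 6, THF, −40 → 0 °C; aq. NH4Cl
Reagents that add atoms: none
Why: Copper-catalysed homoconjugate (1,5-) addition of the aryl Grignard to the doubly activated cyclopropane: SN2-type attack at the unsubstituted CH2 breaks the C1–C6 bond, so the C5 stereocentre is untouched and becomes C4 (R) of the lactone, while the epimerisable malonate-type C3 settles trans (3S) to the new benzyl group.

Step 4
Reactants: 10 methyl (3S,4R)-4-{[3,5-dimethoxy-4-(methoxymethoxy)phenyl]methyl}-2-oxooxolane-3-carboxylate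
Product: 11 (4R)-4-{[3,5-dimethoxy-4-(methoxymethoxy)phenyl]methyl}oxolan-2-one
Conditions: LiCl, H2O, DMSO, 150 °C
Reagents that add atoms: none
Why: Krapcho dealkoxycarbonylation (chloride SN2 at the ester methyl, loss of CO2, protonation) removes the activating ester without touching C4 or the MOM acetal.

Step 5
Reactants: 11 (4R)-4-{[3,5-dimethoxy-4-(methoxymethoxy)phenyl]methyl}oxolan-2-one
Product: 13 (3R,4R)-4-{[3,5-dimethoxy-4-(methoxymethoxy)phenyl]methyl}-3-methyloxolan-2-one, via lithium enolate 12 (not isolated)
Conditions: LDA, THF, −78 °C; then MeI, −78 → −40 °C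
Reagents that add atoms: iodomethane, CI
Why: Kinetic lactone enolate alkylation: methyl iodide approaches the planar enolate anti to the adjacent C4 benzyl group, which sets C3 as R (3,4-trans).

Step 6
Reactants: 14 4-bromo-2-methoxyphenol
Product: 15 4-bromo-2-methoxy-1-(methoxymethoxy)benzene
Conditions: MOMCl, i-Pr2NEt, CH2Cl2, 0 °C → rt
Reagents that add atoms: chloromethyl methyl ether, COCCl
Why: O-Alkylation of the phenol (Williamson-type acetal formation) protects the OH for the bromine–lithium exchange; no stereocentre is involved.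

Step 7
Reactants: 15 4-bromo-2-methoxy-1-(methoxymethoxy)benzene; 13 (3R,4R)-4-{[3,5-dimethoxy-4-(methoxymethoxy)phenyl]methyl}-3-methyloxolan-2-one
Product: 18 (2R,3R)-3-{[3,5-dimethoxy-4-(methoxymethoxy)phenyl]methyl}-1-[3-methoxy-4-(methoxymethoxy)phenyl]-2-methylbutane-1,4-diol (C1 epimers), via aryllithium 16 (not isolated), via hydroxy ketone 17 (not isolated)
Conditions: n-BuLi, THF, −78 °C; then 13, −78 °C; then MeOH, NaBH4, −78 → 0 °C
Reagents that add atoms: none
Why: Bromine–lithium exchange gives 16, whose addition to the lactone carbonyl (nucleophilic acyl substitution) stops at the tetrahedral lithium lactolate at −78 °C, methanol releases hydroxy ketone 17 and NaBH4 reduces it in the same flask; C2 and C3 of 18 (C3 and C4 of the lactone) are not touched, and the new carbinol centre is left as an epimer mixture because it is ionised in the next step.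

Step 8
Reactants: 18 (2R,3R)-3-{[3,5-dimethoxy-4-(methoxymethoxy)phenyl]methyl}-1-[3-methoxy-4-(methoxymethoxy)phenyl]-2-methylbutane-1,4-diol (C1 epimers)
Product: 20 (2R,3R,4R)-2-(4-hydroxy-3-methoxyphenyl)-4-[(4-hydroxy-3,5-dimethoxyphenyl)methyl]-3-methyloxolane, via bis-MOM tetrahydrofuran 19 (not isolated)
Conditions: HCl (ca. 1 M in MeOH), 0 °C → rt
Reagents that add atoms: none
Why: Acid ionises the electron-rich benzylic alcohol to a p-alkoxybenzyl cation (quinone-methide-type SN1), the primary hydroxyl closes the ring 5-exo on the face anti to the neighbouring methyl and, since the closure is reversible, it ends at the all-trans 2R isomer, after which acid-catalysed acetal exchange with methanol removes both MOM groups.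

**Compound list**

1 | dimethyl malonate | COC(=O)CC(=O)OC | starting material
2 | (R)-epichlorohydrin, (2R)-2-(chloromethyl)oxirane | ClC[C@H]1CO1 | starting material
3 | dimethyl 2-[(2R)-3-chloro-2-hydroxypropyl]propanedioate | ClC[C@H](O)CC(C(=O)OC)C(=O)OC | intermediate (not isolated)
4 | dimethyl 2-{[(2R)-oxiran-2-yl]methyl}propanedioate | C1[C@H](O1)CC(C(=O)OC)C(=O)OC | intermediate (not isolated)
5 | dimethyl (2R)-2-(hydroxymethyl)cyclopropane-1,1-dicarboxylate | OC[C@@H]1CC1(C(=O)OC)C(=O)OC | intermediate (not isolated)
6 | methyl (1S,5R)-2-oxo-3-oxabicyclo[3.1.0]hexane-1-carboxylate (cis-fused cyclopropane/γ-lactone) | COC(=O)[C@]12C[C@H]1COC2=O | intermediate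
7 | 4-bromo-2,6-dimethoxyphenol | COc1cc(Br)cc(OC)c1O | starting material
8 | 5-bromo-1,3-dimethoxy-2-(methoxymethoxy)benzene | COCOc1c(OC)cc(Br)cc1OC | intermediate
9 | [3,5-dimethoxy-4-(methoxymethoxy)phenyl]magnesium bromide | COCOc1c(OC)cc([Mg]Br)cc1OC | intermediate (not isolated)
10 | methyl (3S,4R)-4-{[3,5-dimethoxy-4-(methoxymethoxy)phenyl]methyl}-2-oxooxolane-3-carboxylate (3,4-trans) | COC(=O)[C@@H]1[C@@H](Cc2cc(OC)c(OCOC)c(OC)c2)COC1=O | intermediate
11 | (4R)-4-{[3,5-dimethoxy-4-(methoxymethoxy)phenyl]methyl}oxolan-2-one | O=C1C[C@@H](Cc2cc(OC)c(OCOC)c(OC)c2)CO1 | intermediate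
12 | lithium enolate of 11, lithium (4R)-4-(arylmethyl)-4,5-dihydrofuran-2-olate | [Li+].[O-]C1=C[C@@H](Cc2cc(OC)c(OCOC)c(OC)c2)CO1 | intermediate (not isolated)
13 | (3R,4R)-4-{[3,5-dimethoxy-4-(methoxymethoxy)phenyl]methyl}-3-methyloxolan-2-one (3,4-trans) | C[C@@H]1[C@@H](Cc2cc(OC)c(OCOC)c(OC)c2)COC1=O | intermediate
14 | 4-bromo-2-methoxyphenol | COc1cc(Br)ccc1O | starting material
15 | 4-bromo-2-methoxy-1-(methoxymethoxy)benzene | COCOc1ccc(Br)cc1OC | intermediate
16 | [3-methoxy-4-(methoxymethoxy)phenyl]lithium | [Li]c1ccc(OCOC)c(OC)c1 | intermediate (not isolated)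
17 | (2R,3R)-3-{[3,5-dimethoxy-4-(methoxymethoxy)phenyl]methyl}-4-hydroxy-1-[3-methoxy-4-(methoxymethoxy)phenyl]-2-methylbutan-1-one (in equilibrium with its cyclic hemiketal) | C[C@@H](C(=O)c1ccc(OCOC)c(OC)c1)[C@@H](Cc2cc(OC)c(OCOC)c(OC)c2)CO | intermediate (not isolated)
18 | (2R,3R)-3-{[3,5-dimethoxy-4-(methoxymethoxy)phenyl]methyl}-1-[3-methoxy-4-(methoxymethoxy)phenyl]-2-methylbutane-1,4-diol, mixture of C1 epimers | C[C@@H](C(O)c1ccc(OCOC)c(OC)c1)[C@@H](Cc2cc(OC)c(OCOC)c(OC)c2)CO | intermediate
19 | (2R,3R,4R)-4-{[3,5-dimethoxy-4-(methoxymethoxy)phenyl]methyl}-2-[3-methoxy-4-(methoxymethoxy)phenyl]-3-methyloxolane (all-trans) | COc1cc([C@@H]2OC[C@H](Cc3cc(OC)c(OCOC)c(OC)c3)[C@H]2C)ccc1OCOC | intermediate (not isolated)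
20 | (2R,3R,4R)-2-(4-hydroxy-3-methoxyphenyl)-4-[(4-hydroxy-3,5-dimethoxyphenyl)methyl]-3-methyloxolane (all-trans) | COc1cc([C@@H]2OC[C@H](Cc3cc(OC)c(O)c(OC)c3)[C@H]2C)ccc1O | target

**Step count and risks**

Total steps: 8 (steps 2 and 6 are single protections off the main line). Longest linear sequence: 6 steps (1 → 3 → 4 → 5 → 7 → 8).

The three steps most likely to fail:

Step 8 (acid closure and deprotection). The benzylic cation can also be captured irreversibly by the electron-rich syringyl ring (Friedel–Crafts closure to an aryltetralin), and the MOM cleavage needs more acid than the ring closure. The fallback sets out from 18 and comes back at 20. The two events are separated: catalytic camphorsulfonic acid (CH2Cl2, 0 °C) closes the ring and the bis-MOM tetrahydrofuran 19 is isolated. The aryl MOM ethers are then exchanged under buffered, non-protic conditions (TMSOTf, 2,2'-bipyridyl, CH2Cl2, 0 °C) into (2R,3R,4R)-4-{[3,5-dimethoxy-4-(trimethylsilyloxy)phenyl]methyl}-2-[3-methoxy-4-(trimethylsilyloxy)phenyl]-3-methyloxolane F3, which water cleaves at work-up to 20. The finished phenolic tetrahydrofuran therefore never meets free protic acid.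

Step 7 (aryllithium on the lactone, reduction in the same flask). Possible failures are double addition, enolisation with loss of the C3 configuration at the aryl ketone stage, and incomplete reduction. The fallback sets out from 13 and comes back at 18. DIBAL-H (toluene, −78 °C) stops at the lactol (3R,4R)-4-{[3,5-dimethoxy-4-(methoxymethoxy)phenyl]methyl}-3-methyloxolan-2-ol F2. The lactol is deprotonated with i-PrMgCl and its open hydroxy-aldehyde form is trapped by aryllithium 16 (made from 15 as before). This is a plain 1,2-addition to an aldehyde that gives diol 18 directly, with no ketone stage and no separate reduction.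

Step 3 (homoconjugate arylation). The electron-rich bromide may form the Grignard reagent sluggishly, and the reagent may attack the lactone or ester carbonyl instead of the cyclopropane. The fallback sets out from 6 and comes back at 10. Magnesium iodide (THF, 0 °C → rt, then aq. NH4Cl) opens the activated cyclopropane at CH2 with iodide, with the same regiochemistry and the stereocentre untouched, to give methyl (3S,4R)-4-(iodomethyl)-2-oxooxolane-3-carboxylate F1. A nickel-catalysed reductive cross-electrophile coupling of F1 with aryl bromide 8 (NiBr2·glyme, 4,4'-di-tert-butyl-2,2'-bipyridine, Zn, DMA, rt) then makes the benzylic C–C bond through an alkyl radical / aryl-nickel pathway, so no aryl-magnesium or aryl-copper nucleophile is needed.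

**Further compounds**

F1 | step 3 | methyl (3S,4R)-4-(iodomethyl)-2-oxooxolane-3-carboxylate | COC(=O)[C@@H]1[C@@H](CI)COC1=O
F2 | step 7 | (3R,4R)-4-{[3,5-dimethoxy-4-(methoxymethoxy)phenyl]methyl}-3-methyloxolan-2-ol (anomer mixture) | C[C@@H]1[C@@H](Cc2cc(OC)c(OCOC)c(OC)c2)COC1O
F3 | step 8 | (2R,3R,4R)-4-{[3,5-dimethoxy-4-(trimethylsilyloxy)phenyl]methyl}-2-[3-methoxy-4-(trimethylsilyloxy)phenyl]-3-methyloxolane | COc1cc([C@@H]2OC[C@H](Cc3cc(OC)c(O[Si](C)(C)C)c(OC)c3)[C@H]2C)ccc1O[Si](C)(C)C
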